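## Analysis of the target

The target is a pentacycle. An N-methoxycarbonyl indoline is fused through C2 and C3 to an eight-membered amine ring (azocane); the azocane nitrogen is shared with a 3-hydroxypyrrolidine; and a cyclohexane joins indoline C2 to the pyrrolidine carbon next to nitrogen (called Cq below). C2 and Cq are therefore the bridgeheads of an aza-bicyclo[4.2.2]decane, with bridges CH2–CH2, CH2–CH(CO2Me) and N–CH2–CH2–C3. There are five stereocentres: C2 (R), C3 (S), Cq (R), the carbinol carbon (R) and the ester methine (R). C2 and C3 are adjacent and fully substituted, Cq is fully substituted and flanked by the carbinol, and the hydroxyl is cis to the ring CH2 that leads to the ester methine. Because C2 and Cq are bridgeheads, the configuration of one fixes that of the other; C3 and the carbinol are independent of the cage, and the ester methine is the only centre that can epimerise. Sensitive groups are the tertiary amine, two methyl esters, the methyl carbamate and the β-amino ester unit N1–C2–CH(CO2Me). The difficulty lies in the two neighbouring quaternary carbons C2/C3, the α-tertiary amine carbon Cq and the medium ring that links them. The strategy rests on one feature: C2 carries the carbamate nitrogen N1 and the CH–CO2Me carbon, which is the pattern of a Mannich adduct of a 3H-indole, and C3 is quaternary, so such a 3H-indole cannot aromatise.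

## Retrosynthetic reasoning

**Target 35 to geminal diester 32.** The silyl ether 34 is removed last. The ester methine of 34 is traced back to the geminal diester 32 by adding one methoxycarbonyl group. This turns the nucleophilic carbon into a malonate carbon, acidic enough to be enolised under mild conditions. The forward reaction (loss of one ester, then protonation) has to set the methine configuration.

**32 to 3H-indole 29 and methyl chloroformate 30.** The bond from C2 to the malonate carbon and the N1–carbonyl bond are cut together. This is the only disconnection that makes a fully substituted C2 from a planar carbon that already carries N1 and C3. It closes the cyclohexane across the azocane, so C2 is formed under the geometric control of Cq. The forward step must acylate N1 and let the tethered malonate attack C2 before other paths intervene.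

**29 to aldehyde 26 and dimethyl malonate 27 (through 28).** The malonate arm is cut at its C–C bond to Cq–CH2, back to the aldehyde 26. It is cut here, late, for a structural reason: a pyrrolidine N–H with a malonate ester five atoms away would close to a bicyclic γ-lactam. The malonate is therefore introduced only after the ring nitrogen has become tertiary.

**26 to open-chain 3H-indole 24.** The azocane is opened at the N–CH2 bond, which leads back to a primary bromide on the two-carbon chain at C3 and a protected pyrrolidine. The cut is placed at nitrogen and not at C3 because a ring closure at C3 would create that quaternary centre under the influence of remote centres only. The closure is done on the 3H-indole and not on its keto precursor, because in the ketone the free amine could attack the carbonyl next to the doubly activated C3 and split the C2–C3 bond.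

**24 to nitro ketone 22.** The C2=N1 bond is cut to a ketone and an aryl nitro group. Reduction of the nitro group gives the 3H-indole without touching C3.

**22 to methyl ketone 17 and aldehyde 11 (through 21 and 19).** The CH2–CH2 bond between the ketone α-carbon and the carbon on Cq is cut by an aldol disconnection. The ketone in 17 can enolise only toward its methyl group, and the aldehyde 11 cannot enolise, so the union is unambiguous. It joins two fragments that each hold one quaternary centre already made.

**17 to aryl acetate 12 (through 16, 15, 14; alkylating agent 13).** The C3–acetyl bond is cut. C3 is thus set by an enantioselective C-acylation in a small fragment in which it is the only stereocentre. The two-carbon chain comes from alkylation of 12 with 13.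

**11 to keto ester 1 (through 9, 8, 7, 6, 5, 2; allyl bromide 3).** The aldehyde carbon of 11 comes from an allyl group (double-bond shift, then cleavage), and the acetal carbon comes from the ester. Cq is cut at its bond to the allyl CH2: alkylation of the dianion of the hydroxy ester 2 places the new group trans to oxygen. That is the arrangement needed, because the ester-derived arm (the later malonate arm) must be cis to the hydroxyl. The carbinol is set first, by asymmetric hydrogenation of 1.

## Alternatives that were turned down

**Alternative 1:** The azocane is opened at N–CH2 (back to an aldehyde held as a dimethyl acetal on the chain at C3) and the carbinol is taken back to a ketone. This gives the spiro pyrrolidin-3-one A1, whose cyclohexane is then derived from a cycloheptane by a 1,2-shift. In the forward key step a tethered primary amine closes onto a ring ketone to a cyclic imine. On heating, the ring CH2 moves from the neighbouring hydroxyl-bearing carbon to the imine carbon (α-iminol rearrangement). The ring contracts, the old carbinol carbon becomes the pyrrolidinone carbonyl and the imine carbon becomes Cq.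
- *For:* the α-tertiary amine carbon is made without an enolate, in a suprafacial shift that relays the carbinol configuration to Cq. The indoline with C2, C3 and the ester methine is complete before any nitrogen ring is built, so no 3H-indole ester and no competition between iminium and enecarbamate arises. On this point it is stronger than the chosen route.
- *Against:* it presupposes a seven-membered carbocycle that already carries C2, C3 and the ester methine, so the crowded bonds at C2 must be made earlier by means the alternative does not supply. A1 still needs a face-selective reduction of a spiro ketone whose faces differ only through remote groups. It also needs an eight-membered reductive amination of a hindered amine, and as a β-amino ketone A1 can open by retro-Michael reaction.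
- *In its place* the chosen strategy sets the carbinol in its first step by catalyst control, sets Cq next to it by chelation-controlled alkylation, and forms the C2 bonds last under cage control, in fewer steps from commercial materials.

**Alternative 2:** The bond cut is C2–C3. A2 is a cyclohexene whose future C2 is an allylic methine bonded to the quaternary carbon that carries a 2-bromophenyl group and a free carboxylic acid. The retron leads back to an eight-membered lactone, the aryl-acetate ester of an allylic alcohol on the cyclohexene. In the forward key step a strong amide base and a silyl chloride give the silyl ketene acetal. On warming, an Ireland–Claisen shift bonds the aryl-acetate carbon to the far end of the allyl unit as the C–O bond breaks, so the lactone becomes the carbocyclic azocane.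
- *For:* the most hindered C–C bond and the quaternary C3 arise in one intramolecular event through a cyclic transition state, with the ketene acetal geometry fixed by the ring, and the medium ring is first made as a lactone. On control of C3 this is stronger than the chosen route, which relies on an external chiral catalyst for that centre.
- *Against:* the ring-bound ketene acetal must reach a boat-like transition state inside a bridged system. A2 has C2 only as C–H, so the N1–C2 bond to a carbon flanked by C3 and the ester methine must be made afterwards from the aryl bromide by an allylic C–H or alkene amination, for which no dependable method exists at such a position. The alkene must be removed, and the ester methine must survive the strong base.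
- *In its place* the chosen route obtains N1–C2 from a nitro reduction and uses its key step for the C2–C bond with nitrogen already in place. For C3 it offers a short separate fragment whose enantiomeric purity can be checked before coupling.

**Alternative 3:** The pyrrolidine is made last on the finished cage. The carbinol C–O bond is taken back to a C–acetyl bond (Baeyer–Villiger retron), and the 3-acetylpyrrolidine A3 is taken apart by an aza-Cope/Mannich retron into the secondary amine of the azocane, whose neighbouring carbon Cq carries a vinyl carbinol, and formaldehyde (A4). In the forward key step A4 gives an iminium ion; a cationic 2-aza-Cope shift and Mannich closure form the N–CH2, CH2–CH2 and CH(acetyl)–Cq bonds.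
- *For:* three bonds and a ring form in one well-behaved cascade. The nitrogen is never a free pyrrolidine N–H beside ester arms, which is the constraint that forces the late malonate installation in the chosen route. On step economy at that point it is stronger.
- *Against:* after the sigmatropic shift the iminium double bond lies between nitrogen and the bridgehead Cq of the bicyclo[4.2.2] system, which is strained, and Cq must be re-formed in the Mannich step. The acetyl-bearing carbon is epimerisable, so its configuration is thermodynamic and need not be the one required. The oxygen insertion needs a peracid in the presence of a tertiary amine. The whole cage with both C2 bonds must exist beforehand.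
- *In its place* the chosen strategy fixes the carbinol at the outset and needs no oxidation-level change at the end.

Key step: step 19

Remark on the chemistry: the sense of induction of the planar-chiral acylation catalyst in step 10 is taken from its behaviour with other α-aryl silyl ketene acetals and has not been checked here; if the ortho-nitro substrate responds in the opposite sense, the mirror-image catalyst is used and nothing else changes.

## Route

Step 1
Reactants: 1 1-tert-butyl 2-methyl 3-oxopyrrolidine-1,2-dicarboxylate
Product: 2 1-tert-butyl 2-methyl (2R,3R)-3-hydroxypyrrolidine-1,2-dicarboxylate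
Conditions: H2 (50 atm), [RuCl(C6H6)((R)-BINAP)]Cl (1 mol%), CH2Cl2/MeOH, 50 °C
Reagents that add atoms: none
Why: Noyori asymmetric hydrogenation of a β-keto ester; the (R)-BINAP complex of divalent ruthenium should deliver hydrogen to the ketone face that gives the (3R)-carbinol, while C2 equilibrates through the enol (dynamic kinetic resolution) to the trans ester. Only the carbinol centre is carried on, since C2 becomes an enolate carbon in step 2.

Step 2
Reactants: 2 1-tert-butyl 2-methyl (2R,3R)-3-hydroxypyrrolidine-1,2-dicarboxylate; 3 allyl bromide
Product: 5 1-tert-butyl 2-methyl (2S,3R)-3-hydroxy-2-(prop-2-en-1-yl)pyrrolidine-1,2-dicarboxylate, via dilithium alkoxide enolate 4 (not isolated)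
Conditions: LiN(iPr)2 (2.3 equiv), THF, DMPU, −78 → −30 °C; 3, −78 → −20 °C
Reagents that add atoms: allyl bromide (3), C=CCBr
Why: Fráter–Seebach alkylation of a β-hydroxy ester dianion; the electrophile enters anti to the lithium alkoxide on the neighbouring ring carbon, so the allyl group ends trans and the ester cis to oxygen, which fixes Cq. A β-alkoxide is not expelled from the enolate.

Step 3
Reactants: 5 1-tert-butyl 2-methyl (2S,3R)-3-hydroxy-2-(prop-2-en-1-yl)pyrrolidine-1,2-dicarboxylate
Product: 6 1-tert-butyl 2-methyl (2S,3R)-3-[(tert-butyldimethylsilyl)oxy]-2-(prop-2-en-1-yl)pyrrolidine-1,2-dicarboxylate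
Conditions: TBSOTf, 2,6-lutidine, CH2Cl2, −78 → 0 °C
Reagents that add atoms: tert-butyldimethylsilyl triflate, CC(C)(C)[Si](C)(C)OS(=O)(=O)C(F)(F)F
Why: Silylation of a hindered secondary alcohol with the silyl triflate; at low temperature the alcohol reacts before the tert-butyl carbamate.

Step 4
Reactants: 6 1-tert-butyl 2-methyl (2S,3R)-3-[(tert-butyldimethylsilyl)oxy]-2-(prop-2-en-1-yl)pyrrolidine-1,2-dicarboxylate
Product: 7 tert-butyl (2S,3R)-3-[(tert-butyldimethylsilyl)oxy]-2-formyl-2-(prop-2-en-1-yl)pyrrolidine-1-carboxylate
Conditions: iBu2AlH (1.3 equiv), CH2Cl2, −78 °C; Rochelle salt work-up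
Reagents that add atoms: none
Why: Partial reduction of a hindered α-amino ester with iBu2AlH, which stops at the aldehyde oxidation level at −78 °C. The aldehyde has no α-hydrogen and cannot epimerise.

Step 5
Reactants: 7 tert-butyl (2S,3R)-3-[(tert-butyldimethylsilyl)oxy]-2-formyl-2-(prop-2-en-1-yl)pyrrolidine-1-carboxylate
Product: 8 tert-butyl (2S,3R)-3-[(tert-butyldimethylsilyl)oxy]-2-(dimethoxymethyl)-2-(prop-2-en-1-yl)pyrrolidine-1-carboxylate
Conditions: HC(OMe)3, MeOH, pyridinium p-toluenesulfonate (cat.), 40 °C
Reagents that add atoms: trimethyl orthoformate, COC(OC)OC; methanol, CO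
Why: Acetal formation masks the aldehyde that will later carry the malonate, so that only one aldehyde is present in the aldol union; the acetal is released together with the carbamate in step 16.

Step 6
Reactants: 8 tert-butyl (2S,3R)-3-[(tert-butyldimethylsilyl)oxy]-2-(dimethoxymethyl)-2-(prop-2-en-1-yl)pyrrolidine-1-carboxylate
Product: 9 tert-butyl (2S,3R)-3-[(tert-butyldimethylsilyl)oxy]-2-(dimethoxymethyl)-2-[(1E)-prop-1-en-1-yl]pyrrolidine-1-carboxylate
Conditions: [Ir(cod)(PMePh2)2]PF6 (2 mol%, activated with H2, then degassed), THF, rt
Reagents that add atoms: none
Why: Metal hydride-catalysed migration of a terminal double bond by one position to the more stable (E)-disubstituted alkene; this brings the alkene next to Cq so that its cleavage leaves a one-carbon aldehyde.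

Step 7
Reactants: 9 tert-butyl (2S,3R)-3-[(tert-butyldimethylsilyl)oxy]-2-(dimethoxymethyl)-2-[(1E)-prop-1-en-1-yl]pyrrolidine-1-carboxylate
Product: 11 tert-butyl (2R,3R)-3-[(tert-butyldimethylsilyl)oxy]-2-(dimethoxymethyl)-2-formylpyrrolidine-1-carboxylate, via ozonide 10 (not isolated)
Conditions: O3, CH2Cl2, −78 °C; PPh3, −78 °C → rt
Reagents that add atoms: ozone, [O-][O+]=O
Why: Ozonolysis with reductive work-up cleaves the propenyl group to the aldehyde on the arm that is trans to the silyloxy group; the carbamate nitrogen, the acetal and the silyl ether are inert to ozone. The change of descriptor at Cq from (S) to (R) is a priority effect only.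

Step 8
Reactants: 12 methyl 2-(2-nitrophenyl)acetate; 13 (2-bromoethoxy)(tert-butyl)dimethylsilane
Product: 14 methyl 4-[(tert-butyldimethylsilyl)oxy]-2-(2-nitrophenyl)butanoate (racemic)
Conditions: NaH, DMF, 0 °C; 13, 50 °C
Reagents that add atoms: (2-bromoethoxy)(tert-butyl)dimethylsilane (13), BrCCO[Si](C)(C)C(C)(C)C
Why: Alkylation of the stabilised enolate of an o-nitroaryl acetate with a primary bromide; the oxygen is carried as a silyl ether because a 2-haloethyl chain would close to the cyclopropane under base.

Step 9
Reactants: 14 methyl 4-[(tert-butyldimethylsilyl)oxy]-2-(2-nitrophenyl)butanoate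
Product: 15 silyl ketene acetal of 14 (E/Z mixture)
Conditions: LiN(SiMe3)2, THF, −78 °C; Me3SiCl, −78 °C → rt; filtered through Celite under argon and used crude
Reagents that add atoms: chlorotrimethylsilane, C[Si](C)(C)Cl
Why: O-Silylation of the ester enolate; the amide base is hindered and weakly reducing, which suits the nitroarene, and the isomer ratio of 15 is of no consequence for step 10.

Step 10
Reactants: 15 silyl ketene acetal of 14
Product: 16 methyl (2S)-2-acetyl-4-[(tert-butyldimethylsilyl)oxy]-2-(2-nitrophenyl)butanoate
Conditions: Ac2O (1.5 equiv), planar-chiral iron complex (C5Me5)Fe(C12H13N2) [C12H13N2 = 4-(pyrrolidin-1-yl)pyrindinyl; single enantiomer, 5 mol%], Et2O/CH2Cl2, rt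
Reagents that add atoms: acetic anhydride, CC(=O)OC(C)=O
Why: Nucleophile-catalysed enantioselective C-acylation of a silyl ketene acetal; acetate released on acyl transfer to the catalyst removes the silyl group and the acetyl group is then delivered within a chiral ion pair, so both geometric isomers of 15 converge on one enantiomer. This sets the quaternary C3 as (S) in a fragment that holds no other stereocentre.

Step 11
Reactants: 16 methyl (2S)-2-acetyl-4-[(tert-butyldimethylsilyl)oxy]-2-(2-nitrophenyl)butanoate
Product: 17 methyl (2S)-2-acetyl-4-bromo-2-(2-nitrophenyl)butanoate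
Conditions: Ph3PBr2, CH2Cl2, 0 °C → rt
Reagents that add atoms: triphenylphosphine dibromide, BrP(Br)(c1ccccc1)(c1ccccc1)c1ccccc1
Why: Direct conversion of a primary silyl ether into the bromide with the phosphine dihalide (substitution at the CH2–O carbon); no free γ-hydroxy ester appears, which would close to the lactone.

Step 12
Reactants: 17 methyl (2S)-2-acetyl-4-bromo-2-(2-nitrophenyl)butanoate; 11 tert-butyl (2R,3R)-3-[(tert-butyldimethylsilyl)oxy]-2-(dimethoxymethyl)-2-formylpyrrolidine-1-carboxylate
Product: 19 aldol adduct (β-hydroxy ketone, mixture at the new carbinol), via dibutylboron enolate 18 (not isolated)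
Conditions: Bu2BOTf (1.05 equiv), iPr2NEt, CH2Cl2, −78 → 0 °C; 11, −78 → 0 °C; pH 7 buffer, MeOH
Reagents that add atoms: none
Why: Boron-mediated aldol addition of a methyl ketone to a non-enolisable aldehyde; the ketone can enolise only toward CH3 because its other α-carbon is quaternary, and the boron enolate is too weakly basic to attack the bromide or to induce retro-Claisen cleavage. The new carbinol centre is removed in step 13.

Step 13
Reactants: 19 aldol adduct
Product: 21 (E)-enone (methyl (2S,4E)-2-(2-bromoethyl)-2-(2-nitrophenyl)-3-oxopent-4-enoate carrying the pyrrolidine at C5), via mesylate 20 (not isolated)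
Conditions: MsCl, Et3N, CH2Cl2, 0 °C → rt
Reagents that add atoms: none
Why: Mesylation followed by E1cB elimination; triethylamine suffices because the protons removed lie α to the ketone and β to the leaving group.

Step 14
Reactants: 21 (E)-enone
Product: 22 saturated nitro ketone (methyl (2S)-2-(2-bromoethyl)-2-(2-nitrophenyl)-3-oxopentanoate carrying the pyrrolidine at C5)
Conditions: H2 (3 atm), RhCl(PPh3)3 (10 mol%), benzene/EtOH, rt
Reagents that add atoms: none
Why: Homogeneous hydrogenation saturates the disubstituted enone C=C and leaves the nitro group, the alkyl bromide and the acetal untouched.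

Step 15
Reactants: 22 saturated nitro ketone
Product: 24 open-chain 3H-indole (methyl (3S)-3-(2-bromoethyl)-3H-indole-3-carboxylate with the pyrrolidinylethyl chain at C2), via amino ketone 23 (not isolated)
Conditions: TiCl3 (aq., 8 equiv), NH4OAc, acetone/H2O, rt
Reagents that add atoms: none
Why: Trivalent titanium reduces the nitro group to the aniline 23, which condenses with the ketone in a five-membered ring closure faster than it attacks the ester or the bromide; C3 is quaternary, so the product stays a 3H-indole. The buffered medium spares the acetal, and masking the ketone as the imine removes the risk that the amine freed in step 16 splits the C2–C3 bond by attack on the carbonyl.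

Step 16
Reactants: 24 open-chain 3H-indole
Product: 26 tetracyclic aldehyde (azocane closed; CHO on Cq), via amino aldehyde 25 (not isolated)
Conditions: CF3CO2H/CH2Cl2 (1:4), H2O (3 equiv), 0 °C; concentrate; NaHCO3, MeCN (0.003 M), 75 °C
Reagents that add atoms: water, O
Why: Acid removes the tert-butyl carbamate and hydrolyses the acetal; the liberated secondary amine then displaces the primary bromide under high dilution, an intramolecular N-alkylation that closes the azocane. At this stage no ester lies within reach of the N–H through a five- or six-membered transition state, so lactam formation does not compete, and the hindered secondary silyl ether should survive the short acid treatment.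

Step 17
Reactants: 26 tetracyclic aldehyde; 27 dimethyl malonate
Product: 28 alkylidene malonate
Conditions: TiCl4, pyridine, THF, 0 °C → rt
Reagents that add atoms: dimethyl malonate (27), COC(=O)CC(=O)OC
Why: Knoevenagel condensation under titanium tetrachloride/pyridine, conditions suited to a non-enolisable neopentyl aldehyde and free of nucleophilic amine that could attack the ester on C3. The malonate is introduced only now because the ring nitrogen is tertiary and can no longer form a γ-lactam with it.

Step 18
Reactants: 28 alkylidene malonate
Product: 29 azocino-fused 3H-indole malonate (key-step precursor)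
Conditions: Hantzsch ester (diethyl 2,6-dimethyl-1,4-dihydropyridine-3,5-dicarboxylate), SiO2, toluene, 60 °C
Reagents that add atoms: none
Why: Conjugate transfer hydrogenation of the doubly activated alkene by the dihydropyridine; the hindered ketimine of the 3H-indole and the esters are not reduced in the absence of strong acid.

Step 19
Reactants: 29 azocino-fused 3H-indole malonate; 30 methyl chloroformate
Product: 32 pentacyclic geminal diester, via N-acyl indoleninium chloride 31 (not isolated)
Conditions: 30 (1.1 equiv), CH2Cl2, −40 °C; then MgBr2·OEt2 (2 equiv), iPr2NEt (2 equiv, slow addition), −40 → 0 °C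
Reagents that add atoms: methyl chloroformate (30), COC(=O)Cl
Why: Methyl chloroformate acylates the sp2 nitrogen of the 3H-indole to the N-acyl indoleninium chloride 31, which installs the carbamate of the target and makes C2 the electrophile; MgBr2·OEt2 and iPr2NEt then enolise the malonate by chelation and the enolate carbon adds to C2 (acyl-Mannich reaction, the chloroformate-activated counterpart of a Mannich addition of a 1,3-dicarbonyl compound to an imine). The cyclohexane closes in a 6-(enolexo)-exo-trig mode, with the C=N+ bond outside the new ring, and this transannular bond across the azocane completes the bicyclo[4.2.2] core. The only new stereocentre is C2: the malonate carbon hangs from Cq, which is tied to C2 by the CH2–CH2 bridge on one side and by N–CH2–CH2–C3 on the other, so it reaches C2 only from the face on which Cq lies and the two bridgeheads can form only in the mutual arrangement of the target; C3, Cq and the carbinol are not touched. The step needs C–C bond formation to outrun three side paths: loss of a proton from the CH2 next to C2 to give the enecarbamate, methoxycarbonylation of the malonate enolate, and acylation of the tertiary amine. Against the first the substrate offers proximity, since the enolate carbon sits five atoms from C2 inside the medium ring while deprotonation needs external base, which is added last and slowly; the second is avoided by letting the imine consume the chloroformate before any enolate exists; the third is reversible at low temperature and leads nowhere. Because C3 is quaternary the cation cannot escape to an aromatic indole, and once C2 is sp3 and N1 is acylated the product no longer reverts by retro-Mannich cleavage.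

Step 20
Reactants: 32 pentacyclic geminal diester
Product: 34 O-silyl ether of the target, via lithium ester enolate 33 (not isolated)
Conditions: LiCl (3 equiv), H2O (2 equiv), DMSO, 140 °C
Reagents that add atoms: none
Why: Krapcho dealkoxycarbonylation, selective for a geminal diester over isolated methyl esters and the carbamate: chloride removes one ester methyl group, CO2 is lost and the enolate 33 is protonated by water. Protonation should occur on the face that looks toward the unsubstituted CH2–CH2 bridge, away from the bridge that carries C3, which gives the (R)-methine; the enolate cannot expel the carbamate nitrogen because the resulting alkene would lie at the bridgehead C2.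

Step 21
Reactants: 34 O-silyl ether of the target
Product: 35 target CNP0144467.2
Conditions: HF·pyridine, THF/pyridine, 0 °C → rt
Reagents that add atoms: none
Why: Fluoride-mediated cleavage of the silyl ether; the weakly acidic reagent is chosen so that the ester methine is not epimerised and the esters are not attacked.

## Compound list

1 | 1-tert-butyl 2-methyl 3-oxopyrrolidine-1,2-dicarboxylate | COC(=O)C1N(C(=O)OC(C)(C)C)CCC1=O | starting material
2 | 1-tert-butyl 2-methyl (2R,3R)-3-hydroxypyrrolidine-1,2-dicarboxylate | COC(=O)[C@@H]1N(C(=O)OC(C)(C)C)CC[C@H]1O | intermediate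
3 | allyl bromide | C=CCBr | starting material
4 | dilithium alkoxide enolate of 2 | COC(O[Li])=C1N(C(=O)OC(C)(C)C)CC[C@H]1O[Li] | intermediate (not isolated)
5 | 1-tert-butyl 2-methyl (2S,3R)-3-hydroxy-2-(prop-2-en-1-yl)pyrrolidine-1,2-dicarboxylate | COC(=O)[C@@]1(CC=C)N(C(=O)OC(C)(C)C)CC[C@H]1O | intermediate
6 | 1-tert-butyl 2-methyl (2S,3R)-3-[(tert-butyldimethylsilyl)oxy]-2-(prop-2-en-1-yl)pyrrolidine-1,2-dicarboxylate | COC(=O)[C@@]1(CC=C)N(C(=O)OC(C)(C)C)CC[C@H]1O[Si](C)(C)C(C)(C)C | intermediate
7 | tert-butyl (2S,3R)-3-[(tert-butyldimethylsilyl)oxy]-2-formyl-2-(prop-2-en-1-yl)pyrrolidine-1-carboxylate | O=C[C@@]1(CC=C)N(C(=O)OC(C)(C)C)CC[C@H]1O[Si](C)(C)C(C)(C)C | intermediate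
8 | tert-butyl (2S,3R)-3-[(tert-butyldimethylsilyl)oxy]-2-(dimethoxymethyl)-2-(prop-2-en-1-yl)pyrrolidine-1-carboxylate | COC(OC)[C@@]1(CC=C)N(C(=O)OC(C)(C)C)CC[C@H]1O[Si](C)(C)C(C)(C)C | intermediate
9 | tert-butyl (2S,3R)-3-[(tert-butyldimethylsilyl)oxy]-2-(dimethoxymethyl)-2-[(1E)-prop-1-en-1-yl]pyrrolidine-1-carboxylate | COC(OC)[C@@]1(/C=C/C)N(C(=O)OC(C)(C)C)CC[C@H]1O[Si](C)(C)C(C)(C)C | intermediate
10 | ozonide (1,2,4-trioxolane) of 9 | COC(OC)[C@@]1(C2OOC(C)O2)N(C(=O)OC(C)(C)C)CC[C@H]1O[Si](C)(C)C(C)(C)C | intermediate (not isolated)
11 | tert-butyl (2R,3R)-3-[(tert-butyldimethylsilyl)oxy]-2-(dimethoxymethyl)-2-formylpyrrolidine-1-carboxylate | COC(OC)[C@@]1(C=O)N(C(=O)OC(C)(C)C)CC[C@H]1O[Si](C)(C)C(C)(C)C | intermediate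
12 | methyl 2-(2-nitrophenyl)acetate | COC(=O)Cc1ccccc1[N+](=O)[O-] | starting material
13 | (2-bromoethoxy)(tert-butyl)dimethylsilane | BrCCO[Si](C)(C)C(C)(C)C | starting material
14 | methyl 4-[(tert-butyldimethylsilyl)oxy]-2-(2-nitrophenyl)butanoate (racemic) | COC(=O)C(CCO[Si](C)(C)C(C)(C)C)c1ccccc1[N+](=O)[O-] | intermediate
15 | silyl ketene acetal of 14: tert-butyl{[4-methoxy-3-(2-nitrophenyl)-4-[(trimethylsilyl)oxy]but-3-en-1-yl]oxy}dimethylsilane (E/Z mixture) | COC(O[Si](C)(C)C)=C(CCO[Si](C)(C)C(C)(C)C)c1ccccc1[N+](=O)[O-] | intermediate
16 | methyl (2S)-2-acetyl-4-[(tert-butyldimethylsilyl)oxy]-2-(2-nitrophenyl)butanoate | CC(=O)[C@](c1ccccc1[N+](=O)[O-])(C(=O)OC)CCO[Si](C)(C)C(C)(C)C | intermediate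
17 | methyl (2S)-2-acetyl-4-bromo-2-(2-nitrophenyl)butanoate | CC(=O)[C@](c1ccccc1[N+](=O)[O-])(C(=O)OC)CCBr | intermediate
18 | dibutylboron enolate of 17 | C=C(OB(CCCC)CCCC)[C@](c1ccccc1[N+](=O)[O-])(C(=O)OC)CCBr | intermediate (not isolated)
19 | aldol adduct: methyl (2S)-2-(2-bromoethyl)-5-[(2S,3R)-1-(tert-butoxycarbonyl)-3-[(tert-butyldimethylsilyl)oxy]-2-(dimethoxymethyl)pyrrolidin-2-yl]-5-hydroxy-2-(2-nitrophenyl)-3-oxopentanoate (mixture at C5) | COC(OC)[C@@]1(C(O)CC(=O)[C@](c2ccccc2[N+](=O)[O-])(C(=O)OC)CCBr)N(C(=O)OC(C)(C)C)CC[C@H]1O[Si](C)(C)C(C)(C)C | intermediate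
20 | methanesulfonate of 19 | COC(OC)[C@@]1(C(OS(C)(=O)=O)CC(=O)[C@](c2ccccc2[N+](=O)[O-])(C(=O)OC)CCBr)N(C(=O)OC(C)(C)C)CC[C@H]1O[Si](C)(C)C(C)(C)C | intermediate (not isolated)
21 | methyl (2S,4E)-2-(2-bromoethyl)-5-[(2S,3R)-1-(tert-butoxycarbonyl)-3-[(tert-butyldimethylsilyl)oxy]-2-(dimethoxymethyl)pyrrolidin-2-yl]-2-(2-nitrophenyl)-3-oxopent-4-enoate | COC(OC)[C@@]1(/C=C/C(=O)[C@](c2ccccc2[N+](=O)[O-])(C(=O)OC)CCBr)N(C(=O)OC(C)(C)C)CC[C@H]1O[Si](C)(C)C(C)(C)C | intermediate
22 | methyl (2S)-2-(2-bromoethyl)-5-[(2S,3R)-1-(tert-butoxycarbonyl)-3-[(tert-butyldimethylsilyl)oxy]-2-(dimethoxymethyl)pyrrolidin-2-yl]-2-(2-nitrophenyl)-3-oxopentanoate | COC(OC)[C@@]1(CCC(=O)[C@](c2ccccc2[N+](=O)[O-])(C(=O)OC)CCBr)N(C(=O)OC(C)(C)C)CC[C@H]1O[Si](C)(C)C(C)(C)C | intermediate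
23 | amino ketone: the 2-aminophenyl analogue of 22 | COC(OC)[C@@]1(CCC(=O)[C@](c2ccccc2N)(C(=O)OC)CCBr)N(C(=O)OC(C)(C)C)CC[C@H]1O[Si](C)(C)C(C)(C)C | intermediate (not isolated)
24 | methyl (3S)-3-(2-bromoethyl)-2-{2-[(2S,3R)-1-(tert-butoxycarbonyl)-3-[(tert-butyldimethylsilyl)oxy]-2-(dimethoxymethyl)pyrrolidin-2-yl]ethyl}-3H-indole-3-carboxylate | COC(OC)[C@@]1(CCC2=Nc3ccccc3[C@@]2(C(=O)OC)CCBr)N(C(=O)OC(C)(C)C)CC[C@H]1O[Si](C)(C)C(C)(C)C | intermediate
25 | methyl (3S)-3-(2-bromoethyl)-2-{2-[(2S,3R)-3-[(tert-butyldimethylsilyl)oxy]-2-formylpyrrolidin-2-yl]ethyl}-3H-indole-3-carboxylate | O=C[C@@]1(CCC2=Nc3ccccc3[C@@]2(C(=O)OC)CCBr)NCC[C@H]1O[Si](C)(C)C(C)(C)C | intermediate (not isolated)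
26 | tetracyclic aldehyde: 3H-indole fused at C2/C3 to the azocane (C2–CH2–CH2–Cq–N–CH2–CH2–C3), nitrogen shared with the pyrrolidine; Cq (S) bears CHO, the neighbouring carbinol (R) is the TBS ether, C3 (S) bears CO2Me | O=C[C@@]12CCC3=Nc4ccccc4[C@@]3(C(=O)OC)CCN1CC[C@H]2O[Si](C)(C)C(C)(C)C | intermediate
27 | dimethyl malonate | COC(=O)CC(=O)OC | starting material
28 | alkylidene malonate of 26: Cq (R) bears CH=C(CO2Me)2 | COC(=O)C(C(=O)OC)=C[C@@]12CCC3=Nc4ccccc4[C@@]3(C(=O)OC)CCN1CC[C@H]2O[Si](C)(C)C(C)(C)C | intermediate
29 | azocino-fused 3H-indole malonate: as 28 with Cq–CH2–CH(CO2Me)2; Cq (R), carbinol (R), C3 (S) | COC(=O)C(C(=O)OC)C[C@@]12CCC3=Nc4ccccc4[C@@]3(C(=O)OC)CCN1CC[C@H]2O[Si](C)(C)C(C)(C)C | intermediate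
30 | methyl chloroformate | COC(=O)Cl | starting material
31 | N-methoxycarbonyl indoleninium chloride of 29 | COC(=O)C(C(=O)OC)C[C@@]12CCC3=[N+](C(=O)OC)c4ccccc4[C@@]3(C(=O)OC)CCN1CC[C@H]2O[Si](C)(C)C(C)(C)C.[Cl-] | intermediate (not isolated)
32 | pentacyclic geminal diester: N-methoxycarbonyl indoline, cyclohexane closed between C2 and C(CO2Me)2, TBS ether; configurations at C2, C3, Cq and carbinol as in the target | COC(=O)C1(C(=O)OC)C[C@@]23CC[C@@]14N(C(=O)OC)c1ccccc1[C@@]4(C(=O)OC)CCN2CC[C@H]3O[Si](C)(C)C(C)(C)C | intermediate
33 | lithium ester enolate formed from 32 by loss of chloromethane and CO2 | COC(O[Li])=C1C[C@@]23CC[C@@]14N(C(=O)OC)c1ccccc1[C@@]4(C(=O)OC)CCN2CC[C@H]3O[Si](C)(C)C(C)(C)C | intermediate (not isolated)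
34 | O-tert-butyldimethylsilyl ether of the target | COC(=O)[C@@H]1C[C@@]23CC[C@@]14N(C(=O)OC)c1ccccc1[C@@]4(C(=O)OC)CCN2CC[C@H]3O[Si](C)(C)C(C)(C)C | intermediate
35 | CNP0144467.2 | COC(=O)[C@@H]1C[C@@]23CC[C@@]14N(C(=O)OC)c1ccccc1[C@@]4(C(=O)OC)CCN2CC[C@H]3O | target

## Step count and least certain steps

Total: 21 steps. Longest linear sequence: 17 steps (steps 1–7 and 12–21); the aryl fragment takes steps 8–11.

**Step 19 (key step).** The N-acyl indoleninium ion may lose a proton from the CH2 next to C2 and settle as the enecarbamate before the malonate closes the ring. The chloroformate may also carboxylate the malonate enolate or be held by the tertiary amine. Fallback, from 29 back to 32: 29 is treated with methyl chloroformate 30 and Et3N (CH2Cl2, 0 °C), which deliberately gives the enecarbamate F1 (N-methoxycarbonyl 2-alkylidene indoline with the C=C between C2 and the ring CH2). F1 is then exposed to a strong Brønsted acid (TfOH, CH2Cl2, −40 → 0 °C), which protonates the alkene carbon and regenerates the N-acyl indoleninium ion in a medium without base, where the malonate enol closes the ring to 32. Enamide-to-acyliminium cyclisation is an established mode.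

**Step 16.** The eight-membered ring closure by a hindered amine may be slow. That would leave room for intermolecular alkylation, for transfer of the methoxycarbonyl group from C3 to the amine nitrogen with aromatisation to an indole, or for self-condensation through the free aldehyde. Fallback, from 24 back to 26: the N–CH2 bond is made by reductive amination. The bromide of 24 is oxidised (N-methylmorpholine N-oxide, DMSO, 40 °C) to the aldehyde F3. Acid (CF3CO2H, CH2Cl2, H2O) gives the amino dialdehyde F4 as its salt. NaBH(OAc)3 with AcOH in 1,2-dichloroethane at high dilution then reduces the cyclic iminium ion, which only the unhindered CH2–CHO can form, to give 26; the neopentyl aldehyde on Cq and the ketimine react far more slowly.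

**Step 10.** Enantiofacial discrimination may be poor, or of the opposite sense, with the ortho-nitroaryl ketene acetal, and acylation at oxygen may compete. Fallback, from 15 back to 16: acetylation of 15 with acetic anhydride and the achiral catalyst 4-(dimethylamino)pyridine gives the racemic keto ester F2. Its enantiomers are separated by preparative chromatography on a chiral stationary phase, and the (S)-enantiomer is 16.

**Step 17.** The condensation at a neopentyl α-amino aldehyde may be sluggish, and prolonged exposure to Lewis acid and base may lead to loss of the ester on C3 with aromatisation. Fallback, from 26 back to 29, bypassing 28: reductive alkylation of 2,2-dimethyl-1,3-dioxane-4,6-dione with 26 and Hantzsch ester (proline cat., EtOH, rt) gives the alkylated dioxanedione F5. Methanol at 65 °C opens it to the malonic half ester F6 with loss of acetone. Trimethylsilyldiazomethane (MeOH/toluene, 0 °C) gives 29.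

**Step 20.** Protonation of the enolate may occur from both faces, or the methine may equilibrate at 140 °C toward the undesired epimer; the silyl ether may be partly lost (harmless) and other methyl groups may be attacked. Fallback, from 34 (as obtained, mixed at the methine) back to 34: LiN(iPr)2 then PhSeBr (THF, −78 °C) gives the α-phenylselanyl ester F7. H2O2 (CH2Cl2, 0 °C) causes syn-elimination toward the ring CH2 to the unsaturated ester F8. Hydrogenation (H2, palladium on carbon, EtOAc) adds hydrogen from the face flanked by the CH2–CH2 bridge and returns 34 with the (R)-methine.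

## Further compounds

F1 | step 19 | enecarbamate of 29 (N-methoxycarbonyl, C=C between C2 and the ring CH2) | COC(=O)C(C(=O)OC)C[C@@]12C/C=C3/N(C(=O)OC)c4ccccc4[C@@]3(C(=O)OC)CCN1CC[C@H]2O[Si](C)(C)C(C)(C)C
F2 | step 10 | racemic methyl 2-acetyl-4-[(tert-butyldimethylsilyl)oxy]-2-(2-nitrophenyl)butanoate | CC(=O)C(c1ccccc1[N+](=O)[O-])(C(=O)OC)CCO[Si](C)(C)C(C)(C)C
F3 | step 16 | aldehyde from 24 (CH2–CHO in place of CH2–CH2Br at C3) | COC(OC)[C@@]1(CCC2=Nc3ccccc3[C@@]2(C(=O)OC)CC=O)N(C(=O)OC(C)(C)C)CC[C@H]1O[Si](C)(C)C(C)(C)C
F4 | step 16 | amino dialdehyde (formed as its trifluoroacetate salt; free base shown) | O=C[C@@]1(CCC2=Nc3ccccc3[C@@]2(C(=O)OC)CC=O)NCC[C@H]1O[Si](C)(C)C(C)(C)C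
F5 | step 17 | 5-alkyl-2,2-dimethyl-1,3-dioxane-4,6-dione from 26 | CC1(C)OC(=O)C(C[C@@]23CCC4=Nc5ccccc5[C@@]4(C(=O)OC)CCN2CC[C@H]3O[Si](C)(C)C(C)(C)C)C(=O)O1
F6 | step 17 | malonic half ester (monomethyl ester, mixture at the malonate carbon) | COC(=O)C(C(=O)O)C[C@@]12CCC3=Nc4ccccc4[C@@]3(C(=O)OC)CCN1CC[C@H]2O[Si](C)(C)C(C)(C)C
F7 | step 20 | α-phenylselanyl ester of 34 | COC(=O)C1([Se]c5ccccc5)C[C@@]23CC[C@@]14N(C(=O)OC)c1ccccc1[C@@]4(C(=O)OC)CCN2CC[C@H]3O[Si](C)(C)C(C)(C)C
F8 | step 20 | α,β-unsaturated ester (C=C between the ester carbon and the ring CH) | COC(=O)C1=C[C@@]23CC[C@@]14N(C(=O)OC)c1ccccc1[C@@]4(C(=O)OC)CCN2CC[C@H]3O[Si](C)(C)C(C)(C)C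
A1 | alternative 1 | spiro pyrrolidin-3-one | COC(=O)[C@@H]1C[C@@]2(C(=O)CCN2)CC[C@@]13N(C(=O)OC)c1ccccc1[C@@]3(C(=O)OC)CC(OC)OC
A2 | alternative 2 | tetracyclic azocine carboxylic acid | COC(=O)[C@@H]1C[C@@]23C=C[C@@H]1[C@](c1ccccc1Br)(C(=O)O)CCN2CC[C@H]3O[Si](C)(C)C(C)(C)C
A3 | alternative 3 | pentacyclic 3-acetylpyrrolidine | COC(=O)[C@@H]1C[C@@]23CC[C@@]14N(C(=O)OC)c1ccccc1[C@@]4(C(=O)OC)CCN2CC[C@H]3C(C)=O
A4 | alternative 3 | formaldehyde | C=O
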